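**Strategy.** The route rests on opening the cis C4=C5 alkene of the nine-membered oxacycle (O–C3–C4=C5–C6–C7–C8–C9–C10) to a ten-membered thiacycle in which a sulfone links C4 and C5. A Ramberg–Bäcklund reaction then extrudes SO2 and contracts this ring to the nine-membered one in a single operation, creating the strained Z alkene beside the furanone. It exploits C4–H, which is acidified by the sulfone and, vinylogously, by the C1 ketone of the furanone ring, so that halogenation is regioselective. The precursor is a furanone–butyrolactone cyclic sulfone built from a chiral-pool butenolide (C6), with C7, C10 and C8 set by trans radical addition, catalytic pyruvate aldol and directed reduction.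

Key step: step 13

Remark: atom labels C1–C15 are the germacrane labels of the target (C1 ketone, C2=C3, C4=C5 with C15 methyl, C6 and C8 carbinols, C10 quaternary with C14 methyl, C11–C13 lactone unit); the (R,R) bis(oxazoline) antipode is assumed to be the one that gives the (R)-carbinol in step 4, otherwise its enantiomer is used.

**Step 1**
Reactants: 1 (S)-5-(hydroxymethyl)furan-2(5H)-one
Product: 2 (S)-5-{[(tert-butyldimethylsilyl)oxy]methyl}furan-2(5H)-one
Conditions: TBSCl, imidazole, DMF, 0 °C to rt
Reagents that add atoms: tert-butyldimethylsilyl chloride, CC(C)(C)[Si](C)(C)Cl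
Why: Silyl ether formation (alcohol protection) masks the primary C5 hydroxyl for the basic and organometallic steps ahead; the C6 stereocentre is bought with 1 and is not touched.

**Step 2**
Reactants: 2 (S)-5-{[(tert-butyldimethylsilyl)oxy]methyl}furan-2(5H)-one; 3 acetaldehyde
Product: 4 (4S,5S)-4-acetyl-5-{[(tert-butyldimethylsilyl)oxy]methyl}oxolan-2-one
Conditions: (n-Bu4N)4[W10O32] (2 mol %), MeCHO (5 equiv), MeCN, 390 nm LED, rt
Reagents that add atoms: none
Why: Decatungstate-photocatalysed hydroacylation (Giese addition of the acetyl radical formed by hydrogen-atom abstraction from 3) should deliver the acyl group to the β-carbon C7 on the face opposite the C6 silyloxymethyl group, setting C7 trans to C6, the arrangement that is also thermodynamically preferred at this epimerisable centre.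

**Step 3**
Reactants: 4 (4S,5S)-4-acetyl-5-{[(tert-butyldimethylsilyl)oxy]methyl}oxolan-2-one
Product: 5 (4S,5S)-5-{[(tert-butyldimethylsilyl)oxy]methyl}-4-[1-(trimethylsilyloxy)ethenyl]oxolan-2-one
Conditions: LiN(i-Pr)2 (1.05 equiv), TMSCl (internal quench), THF, −78 °C
Reagents that add atoms: trimethylsilyl chloride, C[Si](C)(C)Cl
Why: Kinetic deprotonation of the methyl ketone at the methyl group with in situ silylation (silyl enol ether formation) gives the less substituted enol silane and avoids the C7 enolate, which would expel the lactone oxygen.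

**Step 4**
Reactants: 5 (4S,5S)-5-{[(tert-butyldimethylsilyl)oxy]methyl}-4-[1-(trimethylsilyloxy)ethenyl]oxolan-2-one; 6 methyl pyruvate
Product: 8 methyl (2R)-2-hydroxy-2-methyl-4-oxo-4-[(2S,3S)-2-{[(tert-butyldimethylsilyl)oxy]methyl}-5-oxooxolan-3-yl]butanoate, via trimethylsilyl ether 7 (not isolated)
Conditions: Cu(OTf)2 (10 mol %), (R,R)-t-Bu-box ligand (11 mol %), THF, −78 °C; then 1 M HCl, THF, 0 °C
Reagents that add atoms: none
Why: Copper–bis(oxazoline)-catalysed enantioselective Mukaiyama aldol addition to the chelated pyruvate should create the tertiary C10 carbinol under catalyst control (one ketone face of the five-membered chelate is shielded by a tert-butyl group), independent of the remote C6/C7 centres; acid work-up cleaves the silyl ether 7.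

**Step 5**
Reactants: 8 methyl (2R)-2-hydroxy-2-methyl-4-oxo-4-[(2S,3S)-2-{[(tert-butyldimethylsilyl)oxy]methyl}-5-oxooxolan-3-yl]butanoate
Product: 10 (3R,5S)-3-hydroxy-3-methyl-5-[(2S,3R)-2-{[(tert-butyldimethylsilyl)oxy]methyl}-5-oxooxolan-3-yl]oxolan-2-one (bis-lactone: 12,6-lactone plus 1,8-lactone), via diol ester 9 (not isolated)
Conditions: Me4NBH(OAc)3, MeCN–AcOH (1:1), −30 °C; then CSA (cat.), CH2Cl2, rt
Reagents that add atoms: none
Why: Evans–Saksena hydroxyl-directed reduction: hydride is delivered intramolecularly from the C10 alkoxyborohydride through a chair transition state with the C7 substituent and the C10 methyl equatorial and the slimmer ester axial, which should set C8 syn to C10–O along the chain through C1, and the γ-hydroxy ester 9 then lactonises, masking O8 and leaving a non-enolisable lactone at C1.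

**Step 6**
Reactants: 10 bis-lactone; 11 but-1-yne
Product: 14 hydroxy ynone (trans-12,6-lactone bearing at C7 the chain C8H(OH)–C9H2–C10(OH)(CH3)–C1(=O)–C2≡C3–C4H2–C15H3; in equilibrium with its C1/O8 hemiketal), via lithium but-1-ynide 12 (not isolated), via dilithium enolate alkoxide 13 (not isolated)
Conditions: 10, LiN(i-Pr)2 (2.1 equiv), THF, −78 °C; then 12 (1.3 equiv; from 11, n-BuLi, THF, −78 °C), −78 to −40 °C; AcOH, −78 °C
Reagents that add atoms: none
Why: Acetylide addition to a lactone (ynone synthesis through the stable tetrahedral adduct): the enolisable 12,6-lactone is masked in situ as its lithium enolate 13, so that 12 should attack only the non-enolisable 1,8-lactone carbonyl C1, releasing O8 as the free C8 hydroxyl on work-up; no stereocentre is affected.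

**Step 7**
Reactants: 14 hydroxy ynone
Product: 15 (4R,5S)-5-{[(tert-butyldimethylsilyl)oxy]methyl}-4-{(1S)-2-[(2R)-5-ethyl-2-methyl-3-oxo-2,3-dihydrofuran-2-yl]-1-hydroxyethyl}oxolan-2-one
Conditions: AuCl3 (5 mol %), CH2Cl2, rt
Reagents that add atoms: none
Why: Gold-catalysed 5-endo-dig cycloisomerisation of an α′-hydroxy ynone to a 3(2H)-furanone: the tertiary C10 hydroxyl adds to C3 of the activated alkyne, forming the O–C3 bond with C10 unchanged, while the more remote C8 hydroxyl would have to close a seven-membered ring.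

**Step 8**
Reactants: 15 furanone alcohol
Product: 16 triisopropylsilyl ether of 15 at the C8 oxygen
Conditions: TIPSOTf, 2,6-lutidine, CH2Cl2, −40 to 0 °C
Reagents that add atoms: triisopropylsilyl trifluoromethanesulfonate, CC(C)[Si](OS(=O)(=O)C(F)(F)F)(C(C)C)C(C)C
Why: Silyl ether formation at the secondary C8 hydroxyl with a bulky triisopropylsilyl group, which survives the later bromination, sulfide, oxidation and base steps and prevents O8 from attacking C5 or the lactone.

**Step 9**
Reactants: 16 bis-silyl ether
Product: 17 primary bromide (C5–Br in place of the C5 silyl ether of 16)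
Conditions: Ph3PBr2, CH2Cl2, rt
Reagents that add atoms: dibromotriphenylphosphorane, BrP(Br)(c1ccccc1)(c1ccccc1)c1ccccc1
Why: Direct bromodesilylation of a primary silyl ether with the bromophosphonium reagent (Appel-type SN2 displacement of the silyloxyphosphonium by bromide) turns C5 into an electrophile, the hindered secondary triisopropylsilyl ether reacting much more slowly.

**Step 10**
Reactants: 17 primary bromide
Product: 18 dibromide (17 brominated at C4; both C4 epimers)
Conditions: NBS, AIBN (cat.), PhCF3, 80 °C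
Reagents that add atoms: N-bromosuccinimide, O=C1CCC(=O)N1Br
Why: Wohl–Ziegler radical bromination at the C4 methylene, the only C–H position allylic to the furanone enol-ether double bond (γ to the C1 ketone); the new C4 centre is formed as both epimers, which is immaterial because C4 becomes sp2 in step 13.

**Step 11**
Reactants: 18 dibromide
Product: 19 ten-membered cyclic sulfide (sulfur bridges C4 and C5; both C4 epimers)
Conditions: Na2S·9H2O, EtOH–THF, high dilution (slow addition), rt
Reagents that add atoms: sodium sulfide, [Na+].[Na+].[S-2]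
Why: Double SN2 thioetherification with sulfide (macrocyclisation under high dilution): sulfide should first displace the activated secondary C4 bromide and the resulting thiolate then closes the ten-membered ring at the primary C5 bromide (10-exo-tet).

**Step 12**
Reactants: 19 cyclic sulfide
Product: 20 ten-membered cyclic sulfone
Conditions: mCPBA (2.2 equiv), CH2Cl2, 0 °C to rt
Reagents that add atoms: 3-chloroperoxybenzoic acid, OOC(=O)c1cccc(Cl)c1
Why: Chemoselective sulfide-to-sulfone oxidation with a peracid; the electron-poor furanone double bond and the silyl ethers should not react.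

**Step 13**
Reactants: 20 ten-membered cyclic sulfone
Product: 25 11,13-dihydro-8-O-(triisopropylsilyl)-8-deacyl-lychnopholide (nine-membered oxacycle with Z-C4=C5), via potassium hydroxy carboxylate 21 (not isolated), via α-bromo sulfone 22 (not isolated), via episulfone 23 (not isolated), via ring-contracted hydroxy carboxylate 24 (not isolated)
Conditions: KOH (2.5 equiv), t-BuOH–H2O, 0 °C; then CBr2F2, KOH/Al2O3, t-BuOH–CH2Cl2, 0 °C to rt; then 1 M HCl, 0 °C to rt
Reagents that add atoms: none
Why: Ramberg–Bäcklund ring contraction under Meyers–Chan in situ halogenation: after saponification of the lactone (21), C4–H, the only proton flanked by the sulfone and the vinylogous C1 ketone, is deprotonated and brominated by CBr2F2 (22), the C5 carbanion then displaces bromide to the episulfone 23, which loses SO2 to give the C4=C5 alkene (24), and acidification re-closes the lactone. The closest known reaction type is the Ramberg–Bäcklund contraction of medium-ring α-halo sulfones to cycloalkenes. The episulfone closes 3-exo-tet; the nine-membered oxacycle is not closed by cyclisation but arises from the ten-membered thiacycle by extrusion of the sulfur atom; the lactone re-forms 5-exo-trig. No sp3 stereocentre is created, the C4 epimers converge, and the alkene can only be Z because the cis-fused episulfone and the nine-membered ring exclude the E isomer; C6, C7, C8 and C10 are untouched since only the acyl–oxygen bond of the lactone is broken and re-made. The step needs halogenation at C4 rather than C5, secured by the acidity difference, and 1,3-elimination rather than β-elimination of the C6 oxygen, secured by running the reaction on the hydroxy carboxylate, in which C6 carries a hydroxyl instead of an acyloxy leaving group.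

**Step 14**
Reactants: 25 ring-contracted lactone
Product: 28 8-O-(triisopropylsilyl)-8-deacyl-lychnopholide (α-methylene lactone), via Mannich base 26 (not isolated), via trimethylammonium iodide 27 (not isolated)
Conditions: LiN(i-Pr)2, THF, −78 °C; CH2=NMe2+ I−, −78 °C to rt; MeI, MeOH, rt; NaHCO3 (aq), EtOAc, rt
Reagents that add atoms: Eschenmoser's salt (N,N-dimethylmethyleneiminium iodide), C=[N+](C)C.[I-]
Why: α-Methylenation of a γ-butyrolactone by Mannich reaction of its lithium enolate with Eschenmoser's salt, exhaustive N-methylation and E1cB elimination of trimethylamine; the C11 centre of 26 disappears on elimination, and kinetic deprotonation is expected at the accessible lactone CH2 rather than at the hindered C6–H.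

**Step 15**
Reactants: 28 silyl-protected α-methylene lactone
Product: 29 8-deacyl-lychnopholide (free C8 hydroxyl)
Conditions: HF·pyridine, pyridine, THF, 0 °C to rt
Reagents that add atoms: none
Why: Fluoride-mediated desilylation under buffered acidic conditions frees the C8 hydroxyl without base, which the α-methylene lactone and the dienone would not tolerate.

**Step 16**
Reactants: 29 8-deacyl-lychnopholide; 30 angelic acid ((Z)-2-methylbut-2-enoic acid)
Product: 32 lychnopholide, via mixed anhydride 31 (not isolated)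
Conditions: 30, 2,4,6-trichlorobenzoyl chloride, Et3N, toluene, rt; then 29, toluene, 80 °C
Reagents that add atoms: none
Why: Yamaguchi-type esterification through the preformed 2,4,6-trichlorobenzoyl mixed anhydride 31, run without a nucleophilic amine catalyst so that the (Z)-2-methylbut-2-enoyl group is transferred without isomerisation to the (E) isomer; C8 retains its configuration because the C–O bond is not broken.

**Compound list**

1 | (S)-5-(hydroxymethyl)furan-2(5H)-one | O=C1C=C[C@@H](CO)O1 | starting material
2 | (S)-5-{[(tert-butyldimethylsilyl)oxy]methyl}furan-2(5H)-one | O=C1C=C[C@@H](CO[Si](C)(C)C(C)(C)C)O1 | intermediate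
3 | acetaldehyde | CC=O | starting material
4 | (4S,5S)-4-acetyl-5-{[(tert-butyldimethylsilyl)oxy]methyl}oxolan-2-one (4,5-trans) | CC(=O)[C@H]1CC(=O)O[C@@H]1CO[Si](C)(C)C(C)(C)C | intermediate
5 | (4S,5S)-5-{[(tert-butyldimethylsilyl)oxy]methyl}-4-[1-(trimethylsilyloxy)ethenyl]oxolan-2-one | C=C(O[Si](C)(C)C)[C@H]1CC(=O)O[C@@H]1CO[Si](C)(C)C(C)(C)C | intermediate
6 | methyl pyruvate (methyl 2-oxopropanoate) | CC(=O)C(=O)OC | starting material
7 | trimethylsilyl ether of 8 at the C10 oxygen | COC(=O)[C@](C)(O[Si](C)(C)C)CC(=O)[C@H]1CC(=O)O[C@@H]1CO[Si](C)(C)C(C)(C)C | intermediate (not isolated)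
8 | methyl (2R)-2-hydroxy-2-methyl-4-oxo-4-[(2S,3S)-2-{[(tert-butyldimethylsilyl)oxy]methyl}-5-oxooxolan-3-yl]butanoate | COC(=O)[C@](C)(O)CC(=O)[C@H]1CC(=O)O[C@@H]1CO[Si](C)(C)C(C)(C)C | intermediate
9 | diol ester: 8 with the C8 ketone reduced to the (S)-carbinol (C8–OH and C10–OH syn along the chain through C1) | COC(=O)[C@](C)(O)C[C@H](O)[C@H]1CC(=O)O[C@@H]1CO[Si](C)(C)C(C)(C)C | intermediate (not isolated)
10 | (3R,5S)-3-hydroxy-3-methyl-5-[(2S,3R)-2-{[(tert-butyldimethylsilyl)oxy]methyl}-5-oxooxolan-3-yl]oxolan-2-one (bis-lactone; C8 substituent trans to C10–OH on the 1,8-lactone) | O=C1O[C@@H](C[C@@]1(C)O)[C@H]2CC(=O)O[C@@H]2CO[Si](C)(C)C(C)(C)C | intermediate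
11 | but-1-yne | CCC#C | starting material
12 | lithium but-1-ynide | [Li]C#CCC | intermediate (not isolated)
13 | dilithium derivative of 10 (C10 alkoxide, lithium enolate of the 12,6-lactone) | O=C1O[C@@H](C[C@@]1(C)O[Li])[C@H]2C=C(O[Li])O[C@@H]2CO[Si](C)(C)C(C)(C)C | intermediate (not isolated)
14 | hydroxy ynone: trans-12,6-lactone with the C7 chain C8H(OH)–C9H2–C10(OH)(CH3)–C1(=O)–C≡C–CH2CH3 | CCC#CC(=O)[C@](C)(O)C[C@H](O)[C@H]1CC(=O)O[C@@H]1CO[Si](C)(C)C(C)(C)C | intermediate
15 | (4R,5S)-5-{[(tert-butyldimethylsilyl)oxy]methyl}-4-{(1S)-2-[(2R)-5-ethyl-2-methyl-3-oxo-2,3-dihydrofuran-2-yl]-1-hydroxyethyl}oxolan-2-one | CCC1=CC(=O)[C@@](C)(C[C@H](O)[C@H]2CC(=O)O[C@@H]2CO[Si](C)(C)C(C)(C)C)O1 | intermediate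
16 | C8 triisopropylsilyl ether of 15 | CCC1=CC(=O)[C@@](C)(C[C@H](O[Si](C(C)C)(C(C)C)C(C)C)[C@H]2CC(=O)O[C@@H]2CO[Si](C)(C)C(C)(C)C)O1 | intermediate
17 | primary bromide: 16 with C5–Br in place of the C5 silyl ether | CCC1=CC(=O)[C@@](C)(C[C@H](O[Si](C(C)C)(C(C)C)C(C)C)[C@H]2CC(=O)O[C@@H]2CBr)O1 | intermediate
18 | dibromide: 17 brominated at C4 (1-bromoethyl on the furanone; both C4 epimers) | CC(Br)C1=CC(=O)[C@@](C)(C[C@H](O[Si](C(C)C)(C(C)C)C(C)C)[C@H]2CC(=O)O[C@@H]2CBr)O1 | intermediate
19 | ten-membered cyclic sulfide (S between C4 and C5; furanone-bridged, trans-12,6-lactone, C8–OTIPS; both C4 epimers) | C1C(=O)O[C@@H]2CSC(C)C3=CC(=O)[C@@](C)(C[C@H](O[Si](C(C)C)(C(C)C)C(C)C)[C@@H]12)O3 | intermediate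
20 | ten-membered cyclic sulfone of 19 | C1C(=O)O[C@@H]2CS(=O)(=O)C(C)C3=CC(=O)[C@@](C)(C[C@H](O[Si](C(C)C)(C(C)C)C(C)C)[C@@H]12)O3 | intermediate
21 | potassium hydroxy carboxylate of 20 (lactone opened; C6–OH, C12 carboxylate) | [K+].[O-]C(=O)C[C@H]1[C@H](O)CS(=O)(=O)C(C)C2=CC(=O)[C@@](C)(C[C@@H]1O[Si](C(C)C)(C(C)C)C(C)C)O2 | intermediate (not isolated)
22 | α-bromo sulfone (21 brominated at C4) | [K+].[O-]C(=O)C[C@H]1[C@H](O)CS(=O)(=O)C(C)(Br)C2=CC(=O)[C@@](C)(C[C@@H]1O[Si](C(C)C)(C(C)C)C(C)C)O2 | intermediate (not isolated)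
23 | episulfone (thiirane 1,1-dioxide across C4–C5) | [K+].[O-]C(=O)C[C@H]1[C@H](O)C3C(C)(S3(=O)=O)C2=CC(=O)[C@@](C)(C[C@@H]1O[Si](C(C)C)(C(C)C)C(C)C)O2 | intermediate (not isolated)
24 | ring-contracted hydroxy carboxylate (Z-C4=C5, C6–OH, C12 carboxylate) | [K+].[O-]C(=O)C[C@H]1[C@H](O)/C=C(/C)C2=CC(=O)[C@@](C)(C[C@@H]1O[Si](C(C)C)(C(C)C)C(C)C)O2 | intermediate (not isolated)
25 | 11,13-dihydro-8-O-(triisopropylsilyl)-8-deacyl-lychnopholide | C1C(=O)O[C@@H]2/C=C(/C)C3=CC(=O)[C@@](C)(C[C@H](O[Si](C(C)C)(C(C)C)C(C)C)[C@@H]12)O3 | intermediate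
26 | Mannich base: 25 with CH2NMe2 at C11 (C11 epimers) | CN(C)CC1C(=O)O[C@@H]2/C=C(/C)C3=CC(=O)[C@@](C)(C[C@H](O[Si](C(C)C)(C(C)C)C(C)C)[C@@H]12)O3 | intermediate (not isolated)
27 | trimethylammonium iodide of 26 | C[N+](C)(C)CC1C(=O)O[C@@H]2/C=C(/C)C3=CC(=O)[C@@](C)(C[C@H](O[Si](C(C)C)(C(C)C)C(C)C)[C@@H]12)O3.[I-] | intermediate (not isolated)
28 | 8-O-(triisopropylsilyl)-8-deacyl-lychnopholide | C=C1C(=O)O[C@@H]2/C=C(/C)C3=CC(=O)[C@@](C)(C[C@H](O[Si](C(C)C)(C(C)C)C(C)C)[C@@H]12)O3 | intermediate
29 | 8-deacyl-lychnopholide (C8–OH) | C=C1C(=O)O[C@@H]2/C=C(/C)C3=CC(=O)[C@@](C)(C[C@H](O)[C@@H]12)O3 | intermediate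
30 | angelic acid ((Z)-2-methylbut-2-enoic acid) | C/C=C(/C)C(=O)O | starting material
31 | angelic 2,4,6-trichlorobenzoic mixed anhydride | C/C=C(/C)C(=O)OC(=O)c1c(Cl)cc(Cl)cc1Cl | intermediate (not isolated)
32 | lychnopholide | C=C1C(=O)O[C@@H]2/C=C(/C)C3=CC(=O)[C@@](C)(C[C@H](OC(=O)/C(C)=C\C)[C@@H]12)O3 | target

**Step count.** Total steps: 16. Longest linear sequence: 16 steps (1 to 32).

**Steps most likely to fail**

Step 13 (key step). Under aqueous hydroxide the β-hydroxy sulfone may fragment by retro-aldol cleavage of the C5–C6 bond, or hydroxide may add to the furanone and open it before the contraction takes place. The fallback sets out from 20 and comes back at 25, keeping the ring contraction but removing both hydroxide and any leaving group at C6. The lactone of 20 is opened with pyrrolidine (neat, 40 °C) to the hydroxy pyrrolidine amide F1. Its C6 hydroxyl is silylated (TESOTf, 2,6-lutidine, CH2Cl2) to the triethylsilyl ether F2. F2 is chlorinated at C4 and contracted under anhydrous two-stage Ramberg–Bäcklund conditions (t-BuOK, C2Cl6, THF, −78 °C; then t-BuOK, −78 to 0 °C) to the ring-contracted amide F3. TsOH·H2O in wet THF at 40 °C then removes the triethylsilyl group and lactonises with loss of pyrrolidine to give 25.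

Step 6. Incomplete enolate masking would let the acetylide deprotonate or attack the 12,6-lactone, and the α-oxido 1,8-lactone may add the acetylide only sluggishly. The fallback sets out from 10 and comes back at 15. α-Hydroxy-directed borane reduction (BH3·SMe2, NaBH4 cat., THF) opens only the α-hydroxy lactone and gives the triol F4. TESCl and imidazole give the bis(triethylsilyl) ether F5 at the C1 and C8 oxygens. Swern oxidation converts the primary silyl ether directly into the α-hydroxy aldehyde F6, which cannot compete with a lactone for the nucleophile. Lithium but-1-ynide (2.2 equiv, THF, −78 °C) adds to give the propargylic alcohol F7. MnO2 oxidises it selectively to the ynone F8. AuCl3 cyclises F8 to the silylated furanone F9. PPTS in MeOH at 0 °C removes the secondary triethylsilyl group and returns 15.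

Step 5. Facial selectivity may be poor, because the methyl and ester groups on C10 differ little in size and the C7 centre exerts its own bias on the ketone. The fallback sets out from 8 and comes back at 10 without any new compound. Substrate-directed hydride delivery is replaced by catalyst control, namely hydroxyl-directed Noyori asymmetric hydrogenation with RuCl2[(S)-BINAP] or its (R) antipode (H2, MeOH, 50 °C), the antipode being chosen for the required C8 configuration. The diol ester 9 then lactonises to 10 as before.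

**Further compounds**

F1 | step 13 | hydroxy pyrrolidine amide of sulfone 20 (lactone opened; C6–OH) | O=C(C[C@H]1[C@H](O)CS(=O)(=O)C(C)C2=CC(=O)[C@@](C)(C[C@@H]1O[Si](C(C)C)(C(C)C)C(C)C)O2)N3CCCC3
F2 | step 13 | C6 triethylsilyl ether of F1 | O=C(C[C@H]1[C@H](O[Si](CC)(CC)CC)CS(=O)(=O)C(C)C2=CC(=O)[C@@](C)(C[C@@H]1O[Si](C(C)C)(C(C)C)C(C)C)O2)N3CCCC3
F3 | step 13 | ring-contracted amide (Z-C4=C5; C6–OTES) | O=C(C[C@H]1[C@H](O[Si](CC)(CC)CC)/C=C(/C)C2=CC(=O)[C@@](C)(C[C@@H]1O[Si](C(C)C)(C(C)C)C(C)C)O2)N3CCCC3
F4 | step 6 | triol (C1H2–OH, C8–OH, C10–OH; 12,6-lactone intact) | OC[C@](C)(O)C[C@H](O)[C@H]1CC(=O)O[C@@H]1CO[Si](C)(C)C(C)(C)C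
F5 | step 6 | bis(triethylsilyl) ether of F4 at the C1 and C8 oxygens | CC[Si](CC)(CC)OC[C@](C)(O)C[C@H](O[Si](CC)(CC)CC)[C@H]1CC(=O)O[C@@H]1CO[Si](C)(C)C(C)(C)C
F6 | step 6 | α-hydroxy aldehyde (C1 aldehyde; C8–OTES) | O=C[C@](C)(O)C[C@H](O[Si](CC)(CC)CC)[C@H]1CC(=O)O[C@@H]1CO[Si](C)(C)C(C)(C)C
F7 | step 6 | propargylic alcohol (C1 epimers) | CCC#CC(O)[C@](C)(O)C[C@H](O[Si](CC)(CC)CC)[C@H]1CC(=O)O[C@@H]1CO[Si](C)(C)C(C)(C)C
F8 | step 6 | α′-hydroxy ynone with C8–OTES | CCC#CC(=O)[C@](C)(O)C[C@H](O[Si](CC)(CC)CC)[C@H]1CC(=O)O[C@@H]1CO[Si](C)(C)C(C)(C)C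
F9 | step 6 | C8 triethylsilyl ether of 15 | CCC1=CC(=O)[C@@](C)(C[C@H](O[Si](CC)(CC)CC)[C@H]2CC(=O)O[C@@H]2CO[Si](C)(C)C(C)(C)C)O1
F0 | step 5 | none | none
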